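The vessel was closed, stirred and isothermal, and one earlier run, midnight, had to speak for three new flasks.

| flask | substrate | reagent | temperature | remark | time |
|---|---|---|---|---|---|
| midnight | 0.83 M | 0.50 equiv | 100 °C | run made earlier |  |
| amber | 0.83 M | 1.00 equiv | 100 °C |  | 1.0 h |
| teal | 0.83 M | 1.00 equiv | 80 °C |  | 1.0 h |
| red | 0.83 M | 1.00 equiv | 60 °C |  | 1.0 h |

- midnight (time / min: target / %, side product / %): 2.50: 4, 0; 5.00: 8, 0; 8.00: 20, 3; 10.0: 15, 0; 12.0: 18, 4; 15.0: 22, 4; 20.0: 27, 5

(readings scatter by 2 percentage points)

- the earlier runs do not show what temperature does; that part of a forecast is a guess

* the flask with the highest share of target in all that became target or side product ("all alike" if they lie within 1.5 percentage points) (amber / teal / red / all alike)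
* share of target in all that became target or side product, amber
* share of target in all that became target or side product, teal
* share of target in all that became target or side product, red

Midnight looked contradictory. From 12.0 min to 20.0 min, side product read at a nearly steady ratio to target, 0.185 in the last reading, yet at 10.0 min it read 0% beside 15% target. A steady ratio asks for 2.78% there, over one scatter of 2 percentage points.

So I compared rates at one moment and assumed that side product forms from something the target step leaves behind. Its rate relative to target then grows with target made and, at equal target, falls with reagent charged. With V and P the side product and target as fractions of substrate charged, and e the reagent in equivalents, integration gave the ratio below, as a rough form that takes the reagent as barely spent. I took the lag coefficient L as V/P² at 1.00 equiv, scaled from the last midnight reading, 0.343. That figure carries the scatter of a reading of 5%.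

V/P = L·P·(1.00/e)

This asks only 1.54% at 10.0 min, less than the steady ratio, and so the zero sits within scatter. The early slope, doubled for amber's reagent, gave 0.0320 min⁻¹. Equal charges then gave amber

P = 1.92/(1 + 1.92) = 65.8%

and a share of 81.6%. For teal and red I guessed slower reaction, less target, and so a higher share.

The forecast named red highest, with 83% for amber, 86% for teal and 88% for red, reasoning that “side routes usually have the higher activation energy”.

The flasks gave 78.2% for amber, 87.0% for teal and 95.0% for red.

    substrate + reagent → target + by-product (k = 0.0525 L mol⁻¹ min⁻¹, Ea = 62.0 kJ mol⁻¹)
    substrate + by-product → side product (k = 0.0279 L mol⁻¹ min⁻¹, Ea = 64.0 kJ mol⁻¹)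
    (constants at 100 °C)

Red stood highest, holding 19.1% target. In teal, the target step had half its turnover to the asked time behind it at 0.343 h. The side-product step reached that point later, at 0.592 h. With the target that stood at the asked time, and L carried unchanged from 100 °C, L gave teal 86.7% and red 93.9%, while my amber share of 81.6% stood above the 78.2% of that flask. The teal mixture read at 1.5 h held 53.6% target, where L gave 84.5% and the flask gave 83.8%.

The readings come from a simulation for an exercise; noise was put on by code.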